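The runs were generated by integration for substances that don't exist, noise included.

| flask | starting material | remark | time |
|---|---|---|---|
| autumn | 0.015 M | run made earlier |  |
| noon | 0.076 M | run made earlier |  |
| grey | 0.050 M |  | 50 h |
| amber | 0.012 M |  | 25 h |

| run | time / h | target / % | isomer of the product A / % |
|---|---|---|---|
| autumn | 2.00 | 12.9 | 5.5 |
| autumn | 6.00 | 26.7 | 11.9 |
| autumn | 12.0 | 34.7 | 12.6 |
| autumn | 20.0 | 38.4 | 13.2 |
| autumn | 25.0 | 38.5 | 12.5 |
| noon | 2.00 | 12.1 | 5.8 |
| noon | 6.00 | 26.7 | 10.4 |
| noon | 12.0 | 36.4 | 13.5 |
| noon | 20.0 | 38.2 | 13.3 |
| noon | 25.0 | 37.8 | 12.5 |

(standard deviation of a reading: 0.5 percentage points)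

* which one finishes higher in share of target in all that became target or isomer of the product A or isomer of the product B or isomer of the product C ("neither" within 2 percentage points) (grey / amber / neither)
* share of target in all that became target or isomer of the product A or isomer of the product B or isomer of the product C, grey
* share of target in all that became target or isomer of the product A or isomer of the product B or isomer of the product C, amber

- the earlier runs were read with a standard deviation of 0.5 percentage points
- steps that have been proposed: starting material <-> target; starting material <-> isomer of the product A; starting material <-> isomer of the product B; target <-> isomer of the product C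

The slowness I looked for sat in the last readings: in the mean of autumn and noon, isomer of the product A sagged from 13.2 % at 20.0 h to 12.5 % at 25.0 h, and I read that as a slow drain λ of 0.0117 h⁻¹, a rough reading, since each value carries a scatter of 0.5 percentage points. Autumn at 0.015 M and noon at 0.076 M ended with target at 38.5 % and 37.8 %, so I let the charge drop out, which left grey's extra time as the difference I reckoned with.

I folded this into a drain number θ, the product of λ and grey's extra time over amber, which came to 0.291. Taking the drain at its mean rate and assuming that target's share fell with it, I expected grey's share of target, the selectivity, to be e^(−θ) = 0.747 of amber's. That was enough for the order: even with amber's share as low as the mean target of autumn and noon at 25.0 h, 38.1 %, the gap I expected is 9.6 points, more than the margin of 2 points. It was not enough for the level: in those two runs 49.4 % of the charge went unread at that time, and how much of it remained starting material was open. I committed to amber, with the ratio above.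

The forecast said amber, with 36.5 % for grey and 39 % for amber, a ratio of 0.936, holding that “starting material is nearly gone by 25 h”.

Amber finished higher, at 50.2 % against 40.4 % for grey, a ratio of 0.805.

    starting material ⇌ target (K = 2.40, k = 2.10 × 10⁻⁵ s⁻¹)
    starting material ⇌ isomer of the product A (K = 0.450, k = 9.30 × 10⁻⁶ s⁻¹)
    starting material ⇌ isomer of the product B (K = 0.350, k = 8.70 × 10⁻⁶ s⁻¹)
    target ⇌ isomer of the product C (K = 15.0, k = 5.40 × 10⁻⁶ s⁻¹)

Amber still held 24 % starting material, so its target of 38.1 % stood on 76.0 % of the charge. The flask grey read at 12 h had a share of 53.7 %; carried to 25 h with θ taken in proportion to the hours, that gives 46.1 %, where amber stands at 50.2 %.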